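Assumption: the four phenols are carried as methoxymethyl ethers, not methyl ethers, because cleaving four aryl methyl ethers at the end would need reagents that attack the diarylalkyne, the benzylic alcohol or the triaryl carbinol; the target is treated as the achiral quinone methide of the SMILES.

## Analysis of the target

Selaginellin is built from five six-membered carbocycles that are not fused: a central benzene (ring A), a cyclohexa-2,5-dienone joined to ring A through an exocyclic methide carbon, and three 4-hydroxyphenyl rings, one on the methide carbon, one on C2 of ring A and one at the end of the ethynyl group on C6. Ring A is numbered so that C1 carries the methide carbon, C2 the aryl group, C3 and C4 hydrogen, C5 the CH2OH group and C6 the arylethynyl group. There is no stereogenic centre and no configured double bond, because the dienone ring is symmetric and the proton shift that exchanges the phenol and dienone rings averages any twist about the C1–methide bond, so no stereochemical task arises. The sensitive groups are the quinone methide, which is the dehydrated form of a triaryl carbinol, the diarylalkyne, which is wedged between two benzylic carbons whose oxygen atoms sit within reach for 5-exo or 6-endo addition, the primary benzylic alcohol and the four phenols. The difficulty is ring A, in which C5, C6, C1 and C2 carry four different, contiguous carbon substituents with the two bulkiest side by side, an arrangement that stepwise aromatic substitution cannot set reliably. The strategy rests on two features of ring A: C1 and C6 each carry one extra carbon (the methide carbon and the inner alkyne carbon) that an oxygen can bridge into a five-membered lactone, and C3 and C4 carry only hydrogen. Ring A is therefore the sum of three alkynes, two of them linked by an ester and the third being acetylene.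

## Retrosynthetic reasoning

**Quinone methide to protected carbinol (24 from 22 via 23).** The exocyclic C=C of selaginellin 24 does not need to be built. A bis(4-hydroxyphenyl)aryl carbinol forms it by losing its hydroxyl group, giving the triarylmethylium ion 23, and then a phenolic proton. The target is therefore traced to carbinol 22, with the phenols as methoxymethyl ethers and the primary alcohol as a silyl ether. All five protecting groups and the carbinol C–O bond respond to aqueous acid, so one operation should unmask and ionise.

**Aryl–alkyne bond (22 from 21 and 2).** The sp–sp2 bond between the alkyne and the outer ring is cut. This leaves terminal alkyne 21, whose triple bond can be traced to a carbonyl group, and aryl iodide 2, which is also the source of the other arylalkyne. The forward coupling must run at room temperature so that the free tertiary hydroxyl does not add to the alkyne.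

**Alkyne to lactone (21 from 19 via 20, 19 from 18).** Removing the terminal alkyne carbon gives aldehyde 20, which exists as its closed form, lactol 19, and this comes from lactone 18. The gain is that the C6 carbon and the carbinol oxygen sit in one robust five-membered lactone with both aryl groups already on the carbinol carbon. That ring shields the ionisable carbinol and stores the future alkyne carbon at the carboxyl level. Forward, a partial reduction and a one-carbon homologation open the ring and free the carbinol.

**Ring A (18 from 16 and 17).** This is the central disconnection. Three ring bonds are cut: C1–C6, C2–C3 and C4–C5. This unravels both ring A and the lactone into diyne ester 16 and acetylene 17. The cut is made here because the three-atom ester tether dictates which alkyne carbons join, and acetylene has no orientation. The four contiguous substituents are thus placed without any regiochemical choice. The forward reaction must assemble three alkynes on one metal centre without ionising the tertiary propargylic ester.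

**Ester (16 from 9 and 14).** The acyl–oxygen bond is cut to give tertiary propargylic alcohol 9 and ynoyl chloride 14. The alkoxide 15 of a hindered tertiary alcohol needs the most reactive acyl donor, and 14 has no α-hydrogen, so the acylation cannot be diverted by dehydrochlorination.

**Carbinol (9 from 5 and 7).** The bond between the carbinol carbon and the alkyne is cut. This gives the non-enolisable diaryl ketone 7 and arylalkyne 5, joined forward through acetylide 8.

**Small building blocks.** Acid chloride 14 comes from acid 13, which arises by carboxylation of acetylide 12, made from silyl ether 11 of propargyl alcohol 10. Alkyne 5 comes from iodide 2 and silylacetylene 3 through silylalkyne 4. Iodide 2 and ketone 7 are the methoxymethyl ethers of 4-iodophenol 1 and dihydroxybenzophenone 6.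

## Alternatives that were turned down

**Alternative 1: pyranone–alkyne cycloaddition.**
- Disconnection: ring A is cut at C1–C6 and C2–C3. This gives methyl 6-[(4-methoxyphenyl)ethynyl]-2-oxo-2H-pyran-5-carboxylate A2 and 1,1',1''-(prop-1-yne-1,3,3-triyl)tris(4-methoxybenzene) A3.
- Key step: an inverse-demand Diels–Alder addition of alkyne A3 across the pyranone diene of A2, then decarboxylative cycloreversion of the bridged lactone. This would give methyl 3-[bis(4-methoxyphenyl)methyl]-4-(4-methoxyphenyl)-2-[(4-methoxyphenyl)ethynyl]benzoate A1.
- For: it is convergent and metal-free, and benzoate A1 would hold ring A with all four substituents, including the intact diarylalkyne, after one step.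
- Against: the needed orientation places the bulky diarylmethyl end of A3 next to the alkynyl-bearing carbon of A2. Only a weak electronic difference between the two alkyne carbons supports this orientation. A3 is an unactivated internal alkyne, so forcing temperatures would be needed, and the pendant alkyne of A2 can itself act as dienophile. After the cycloaddition the triarylmethane C–H of A1 must be oxidised, the ester of A1 reduced, and four methyl ethers cleaved beside the alkyne.
- Comparison: on convergence and step count this alternative is stronger, because the alkyne of A1 needs neither homologation nor cross-coupling. The chosen strategy offers regiochemistry fixed by a tether, a reaction near room temperature, and the carbinol carbon already at its final oxidation level.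

**Alternative 2: formal [3+3] salicylate annulation.**
- Disconnection: ring A is cut at C4–C5 and C1–C2. This gives 1-methoxy-1,3-bis(trimethylsilyloxy)-5-(triisopropylsilyloxy)penta-1,3-diene A5 and 3,3-dimethoxy-1-(4-methoxyphenyl)propan-1-one A6.
- Key step: Lewis acid-mediated attack of the diene terminus of A5 on the acetal of A6, then aldol condensation onto the aryl ketone and aromatisation. This would give methyl 2-hydroxy-6-(4-methoxyphenyl)-3-{[(triisopropylsilyl)oxy]methyl}benzoate A4.
- For: the regiochemistry is defined, the partners are cheap and acyclic, and no precious metal or ionisable intermediate is involved. The phenol of A4 can become a triflate that couples directly with an arylacetylene.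
- Against: the step forms only two bonds and one ring. The ester of A4 then sits between two ortho substituents, and two aryl nucleophiles must add to it to make the carbinol. This is the most hindered carbon of the molecule. The allylic silyloxy group of A5 may be lost under the Lewis acid. The methyl ether of A4 and those added later remain a problem.
- Comparison: this alternative is stronger for the alkyne, which takes one coupling instead of a homologation plus a coupling. The chosen strategy offers three C–C bonds and two rings in one step, and it has the diaryl carbinol carbon attached to C1 before ring A exists.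

**Alternative 3: alkyne by carbene rearrangement of a diaryl ketone.**
- Disconnection: the alkyne is traced to {6-[(tert-butyldimethylsilyloxy)methyl]-2-[methoxybis(4-methoxyphenyl)methyl]-3-(4-methoxyphenyl)phenyl}(4-methoxyphenyl)methanone A8 and lithium (trimethylsilyl)diazomethanide A9.
- Key step: addition of A9 to the ketone of A8, Peterson elimination, loss of N2 and a 1,2-aryl shift of the alkylidene carbene. This would give tert-butyl{[3-[methoxybis(4-methoxyphenyl)methyl]-4-(4-methoxyphenyl)-2-[(4-methoxyphenyl)ethynyl]phenyl]methoxy}dimethylsilane A7.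
- For: the diarylalkyne of A7 forms in one operation without palladium, and the carbinol of A7 is capped as a methyl ether, so no free alkoxide sits beside the new alkyne.
- Against: no ring is formed, so the contiguous substitution of ring A must come from elsewhere. The carbonyl of A8 lies between two ortho substituents, one of them a triarylmethyl group, so the addition of A9 is doubtful. The carbene could also insert into the neighbouring benzylic C–H bond. The four aryl methyl ethers of A7 remain to be cleaved.
- Comparison: as an endgame the route through A7 is one step shorter than the chosen homologation and coupling, and it avoids the hydroxy alkyne. The chosen strategy offers what this alternative lacks, namely a regiodefined construction of ring A.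

Key step: step 10

## Route

Step 1
Reactants: 1 4-iodophenol
Product: 2 1-iodo-4-(methoxymethoxy)benzene
Conditions: NaH, MOMCl, DMF, 0 °C → rt
Reagents that add atoms: chloromethyl methyl ether, COCCl
Why: Williamson-type O-alkylation of the sodium phenoxide with a reactive α-chloro ether should be fast and clean.

Step 2
Reactants: 2 1-iodo-4-(methoxymethoxy)benzene; 3 ethynyltrimethylsilane
Product: 4 {[4-(methoxymethoxy)phenyl]ethynyl}trimethylsilane
Conditions: PdCl2(PPh3)2 (2 mol %), CuI (4 mol %), Et3N, THF, rt
Reagents that add atoms: none
Why: Sonogashira coupling of an aryl iodide should proceed at room temperature, and the silyl group blocks double coupling.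

Step 3
Reactants: 4 {[4-(methoxymethoxy)phenyl]ethynyl}trimethylsilane
Product: 5 1-ethynyl-4-(methoxymethoxy)benzene
Conditions: K2CO3 (cat.), MeOH, rt
Reagents that add atoms: none
Why: Methoxide-induced protodesilylation of the alkynylsilane should leave the base-stable acetal untouched.

Step 4
Reactants: 6 bis(4-hydroxyphenyl)methanone
Product: 7 bis[4-(methoxymethoxy)phenyl]methanone
Conditions: NaH, MOMCl, DMF, 0 °C → rt
Reagents that add atoms: chloromethyl methyl ether, COCCl
Why: Double O-alkylation of the bis-phenoxide, the same Williamson-type reaction as in step 1.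

Step 5
Reactants: 5 1-ethynyl-4-(methoxymethoxy)benzene; 7 bis[4-(methoxymethoxy)phenyl]methanone
Product: 9 1,1,3-tris[4-(methoxymethoxy)phenyl]prop-2-yn-1-ol, via lithium arylacetylide 8 (not isolated)
Conditions: n-BuLi, THF, −78 °C; then 7, −78 → 0 °C; H2O quench
Reagents that add atoms: none
Why: 1,2-Addition of a lithium acetylide to a non-enolisable diaryl ketone should be clean; a neutral quench avoids Meyer–Schuster rearrangement of the acid-sensitive propargylic alcohol.

Step 6
Reactants: 10 prop-2-yn-1-ol
Product: 11 tert-butyldimethyl(prop-2-yn-1-yloxy)silane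
Conditions: TBSCl, imidazole, CH2Cl2, 0 °C → rt
Reagents that add atoms: tert-butyldimethylsilyl chloride, CC(C)(C)[Si](C)(C)Cl
Why: Standard imidazole-promoted silylation of a primary alcohol.

Step 7
Reactants: 11 tert-butyldimethyl(prop-2-yn-1-yloxy)silane
Product: 13 4-(tert-butyldimethylsilyloxy)but-2-ynoic acid, via lithium acetylide 12 (not isolated)
Conditions: n-BuLi, THF, −78 °C; CO2, −78 °C → rt; cold 1 M HCl to pH 3
Reagents that add atoms: carbon dioxide, O=C=O
Why: Carboxylation of a lithium acetylide should give the ynoic acid, and a brief cold acidification spares the primary silyl ether.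

Step 8
Reactants: 13 4-(tert-butyldimethylsilyloxy)but-2-ynoic acid
Product: 14 4-(tert-butyldimethylsilyloxy)but-2-ynoyl chloride
Conditions: 1-chloro-N,N,2-trimethylprop-1-en-1-amine, CH2Cl2, 0 °C → rt; concentrated and used crude
Reagents that add atoms: 1-chloro-N,N,2-trimethylprop-1-en-1-amine, CC(C)=C(Cl)N(C)C
Why: The Ghosez α-chloroenamine forms acid chlorides under neutral conditions without releasing HCl, so neither the silyl ether nor the triple bond should suffer.

Step 9
Reactants: 9 1,1,3-tris[4-(methoxymethoxy)phenyl]prop-2-yn-1-ol; 14 4-(tert-butyldimethylsilyloxy)but-2-ynoyl chloride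
Product: 16 1,1,3-tris[4-(methoxymethoxy)phenyl]prop-2-yn-1-yl 4-(tert-butyldimethylsilyloxy)but-2-ynoate, via lithium alkoxide 15 (not isolated)
Conditions: n-BuLi (1.0 equiv), THF, −78 °C; then 14, −78 → −20 °C; aq. NaHCO3; chromatography on Et3N-deactivated silica
Reagents that add atoms: none
Why: O-Acylation of a preformed lithium tertiary alkoxide with an acid chloride is the standard access to hindered tertiary esters; 14 has no α-hydrogen, so no ketene can form, and the low temperature favours attack at the carbonyl over conjugate addition.

Step 10
Reactants: 16 1,1,3-tris[4-(methoxymethoxy)phenyl]prop-2-yn-1-yl 4-(tert-butyldimethylsilyloxy)but-2-ynoate; 17 acetylene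
Product: 18 7-[(tert-butyldimethylsilyloxy)methyl]-3,3,4-tris[4-(methoxymethoxy)phenyl]isobenzofuran-1(3H)-one
Conditions: RhCl(PPh3)3 (5 mol %), acetylene (1 atm), toluene, 25 → 40 °C, slow addition of 16
Reagents that add atoms: none
Why: Loss of a phosphine from RhCl(PPh3)3 should give a monovalent rhodium fragment that binds both alkynes of 16, and oxidative cyclisation then joins the two tether-proximal alkyne carbons, so that the new C1–C6 bond closes the five-membered lactone as part of a bicyclic trivalent rhodacyclopentadiene. Acetylene 17 then inserts into a Rh–C bond, forming one of the bonds C2–C3 and C4–C5, and C–C reductive elimination forms the other, closing ring A as a six-membered carbocycle and returning monovalent rhodium. The closest known reaction type is the rhodium-catalysed [2+2+2] cycloaddition of propargyl alkynoates with alkynes to give phthalides. No stereocentre is formed. Regiochemistry is not at issue, because the three-atom ester tether fixes which carbons of the diyne meet and acetylene is symmetric, so the aryl group must end on C2 and the silyloxymethyl group on C5. The step needs chemoselectivity for cross-cyclotrimerisation, which the intramolecular first step, the fully substituted and hindered alkyne termini of 16 and the excess of small acetylene should secure. It also needs the tertiary propargylic C–O bond to survive, which the neutral chloride complex, the absence of silver or other Lewis acid additives, the non-polar aprotic solvent and a temperature of at most 40 °C are chosen to ensure. The geminal diaryl groups should favour the folded rotamer in which both alkynes reach one metal centre.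

Step 11
Reactants: 18 7-[(tert-butyldimethylsilyloxy)methyl]-3,3,4-tris[4-(methoxymethoxy)phenyl]isobenzofuran-1(3H)-one
Product: 19 7-[(tert-butyldimethylsilyloxy)methyl]-3,3,4-tris[4-(methoxymethoxy)phenyl]-1,3-dihydroisobenzofuran-1-ol (racemic at C1)
Conditions: i-Bu2AlH (1.3 equiv), CH2Cl2, −78 °C; aq. potassium sodium tartrate
Reagents that add atoms: none
Why: Partial reduction of a lactone with i-Bu2AlH stops at the aluminium hemiacetal at −78 °C; the new lactol centre forms without control as a racemate and is destroyed in step 12.

Step 12
Reactants: 19 7-[(tert-butyldimethylsilyloxy)methyl]-3,3,4-tris[4-(methoxymethoxy)phenyl]-1,3-dihydroisobenzofuran-1-ol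
Product: 21 {3-[(tert-butyldimethylsilyloxy)methyl]-2-ethynyl-6-[4-(methoxymethoxy)phenyl]phenyl}bis[4-(methoxymethoxy)phenyl]methanol, via hydroxy aldehyde 20 (not isolated)
Conditions: dimethyl (1-diazo-2-oxopropyl)phosphonate (3 equiv), K2CO3, MeOH/THF, 0 °C → rt
Reagents that add atoms: dimethyl (1-diazo-2-oxopropyl)phosphonate, COP(=O)(OC)C(=[N+]=[N-])C(C)=O
Why: Seyferth–Gilbert homologation in the Ohira–Bestmann form should act on lactols through their open hydroxy aldehyde; the aryl-substituted diazoalkene loses nitrogen and undergoes a fast 1,2-hydrogen shift to the terminal alkyne, and the acetals and the silyl ether are stable to carbonate in methanol.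

Step 13
Reactants: 21 {3-[(tert-butyldimethylsilyloxy)methyl]-2-ethynyl-6-[4-(methoxymethoxy)phenyl]phenyl}bis[4-(methoxymethoxy)phenyl]methanol; 2 1-iodo-4-(methoxymethoxy)benzene
Product: 22 {3-[(tert-butyldimethylsilyloxy)methyl]-6-[4-(methoxymethoxy)phenyl]-2-{[4-(methoxymethoxy)phenyl]ethynyl}phenyl}bis[4-(methoxymethoxy)phenyl]methanol
Conditions: Pd(PPh3)4 (5 mol %), CuI (10 mol %), Et3N/THF, degassed, rt
Reagents that add atoms: none
Why: Sonogashira coupling of a terminal arylalkyne with an aryl iodide should run at room temperature, where the hindered tertiary hydroxyl should not add to the alkyne.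

Step 14
Reactants: 22 {3-[(tert-butyldimethylsilyloxy)methyl]-6-[4-(methoxymethoxy)phenyl]-2-{[4-(methoxymethoxy)phenyl]ethynyl}phenyl}bis[4-(methoxymethoxy)phenyl]methanol
Product: 24 selaginellin, 4-{[3-(hydroxymethyl)-6-(4-hydroxyphenyl)-2-[(4-hydroxyphenyl)ethynyl]phenyl](4-hydroxyphenyl)methylidene}cyclohexa-2,5-dien-1-one, via triarylmethylium chloride 23 (not isolated)
Conditions: 3 M aq. HCl/THF, 40 °C; then aq. NaHCO3 to pH 6–7
Reagents that add atoms: none
Why: Acid-catalysed acetal hydrolysis and silyl ether solvolysis should free the five hydroxyl groups while SN1 ionisation of the carbinol gives the stabilised cation 23; once the molecule is a cation, further protonation of the alkyne is disfavoured, water as the only nucleophile returns any benzylic cation to the alcohol, and neutralisation removes a phenolic proton to give the quinone methide.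

## Compound list

1 | 4-iodophenol | Oc1ccc(I)cc1 | starting material
2 | 1-iodo-4-(methoxymethoxy)benzene | COCOc1ccc(I)cc1 | intermediate
3 | ethynyltrimethylsilane | C#C[Si](C)(C)C | starting material
4 | {[4-(methoxymethoxy)phenyl]ethynyl}trimethylsilane | COCOc1ccc(cc1)C#C[Si](C)(C)C | intermediate
5 | 1-ethynyl-4-(methoxymethoxy)benzene | COCOc1ccc(cc1)C#C | intermediate
6 | bis(4-hydroxyphenyl)methanone | O=C(c1ccc(O)cc1)c1ccc(O)cc1 | starting material
7 | bis[4-(methoxymethoxy)phenyl]methanone | COCOc1ccc(cc1)C(=O)c1ccc(OCOC)cc1 | intermediate
8 | lithium [4-(methoxymethoxy)phenyl]acetylide | [Li+].[C-]#Cc1ccc(OCOC)cc1 | intermediate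
9 | 1,1,3-tris[4-(methoxymethoxy)phenyl]prop-2-yn-1-ol | COCOc1ccc(cc1)C#CC(O)(c1ccc(OCOC)cc1)c1ccc(OCOC)cc1 | intermediate
10 | prop-2-yn-1-ol | C#CCO | starting material
11 | tert-butyldimethyl(prop-2-yn-1-yloxy)silane | C#CCO[Si](C)(C)C(C)(C)C | intermediate
12 | lithium 3-(tert-butyldimethylsilyloxy)prop-1-yn-1-ide | [Li+].[C-]#CCO[Si](C)(C)C(C)(C)C | intermediate
13 | 4-(tert-butyldimethylsilyloxy)but-2-ynoic acid | OC(=O)C#CCO[Si](C)(C)C(C)(C)C | intermediate
14 | 4-(tert-butyldimethylsilyloxy)but-2-ynoyl chloride | ClC(=O)C#CCO[Si](C)(C)C(C)(C)C | intermediate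
15 | lithium 1,1,3-tris[4-(methoxymethoxy)phenyl]prop-2-yn-1-olate | [Li+].[O-]C(C#Cc1ccc(OCOC)cc1)(c1ccc(OCOC)cc1)c1ccc(OCOC)cc1 | intermediate
16 | 1,1,3-tris[4-(methoxymethoxy)phenyl]prop-2-yn-1-yl 4-(tert-butyldimethylsilyloxy)but-2-ynoate | COCOc1ccc(cc1)C#CC(OC(=O)C#CCO[Si](C)(C)C(C)(C)C)(c1ccc(OCOC)cc1)c1ccc(OCOC)cc1 | intermediate
17 | acetylene | C#C | starting material
18 | 7-[(tert-butyldimethylsilyloxy)methyl]-3,3,4-tris[4-(methoxymethoxy)phenyl]isobenzofuran-1(3H)-one | O=C1OC(c2ccc(OCOC)cc2)(c2ccc(OCOC)cc2)c2c(-c3ccc(OCOC)cc3)ccc(CO[Si](C)(C)C(C)(C)C)c12 | intermediate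
19 | 7-[(tert-butyldimethylsilyloxy)methyl]-3,3,4-tris[4-(methoxymethoxy)phenyl]-1,3-dihydroisobenzofuran-1-ol (racemic) | OC1OC(c2ccc(OCOC)cc2)(c2ccc(OCOC)cc2)c2c(-c3ccc(OCOC)cc3)ccc(CO[Si](C)(C)C(C)(C)C)c12 | intermediate
20 | 6-[(tert-butyldimethylsilyloxy)methyl]-2-{hydroxybis[4-(methoxymethoxy)phenyl]methyl}-3-[4-(methoxymethoxy)phenyl]benzaldehyde | O=Cc1c(CO[Si](C)(C)C(C)(C)C)ccc(-c2ccc(OCOC)cc2)c1C(O)(c1ccc(OCOC)cc1)c1ccc(OCOC)cc1 | intermediate
21 | {3-[(tert-butyldimethylsilyloxy)methyl]-2-ethynyl-6-[4-(methoxymethoxy)phenyl]phenyl}bis[4-(methoxymethoxy)phenyl]methanol | C#Cc1c(CO[Si](C)(C)C(C)(C)C)ccc(-c2ccc(OCOC)cc2)c1C(O)(c1ccc(OCOC)cc1)c1ccc(OCOC)cc1 | intermediate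
22 | {3-[(tert-butyldimethylsilyloxy)methyl]-6-[4-(methoxymethoxy)phenyl]-2-{[4-(methoxymethoxy)phenyl]ethynyl}phenyl}bis[4-(methoxymethoxy)phenyl]methanol | COCOc1ccc(cc1)C#Cc1c(CO[Si](C)(C)C(C)(C)C)ccc(-c2ccc(OCOC)cc2)c1C(O)(c1ccc(OCOC)cc1)c1ccc(OCOC)cc1 | intermediate
23 | {3-(hydroxymethyl)-6-(4-hydroxyphenyl)-2-[(4-hydroxyphenyl)ethynyl]phenyl}bis(4-hydroxyphenyl)methylium chloride | OCc1ccc(-c2ccc(O)cc2)c([C+](c2ccc(O)cc2)c2ccc(O)cc2)c1C#Cc1ccc(O)cc1.[Cl-] | intermediate
24 | selaginellin | O=C1C=CC(=C(c2ccc(O)cc2)c2c(-c3ccc(O)cc3)ccc(CO)c2C#Cc2ccc(O)cc2)C=C1 | target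

## Step count and risks

Total step count: 14. Longest linear sequence: 10 steps (steps 1, 2, 3, 5, 9, 10, 11, 12, 13, 14, from 4-iodophenol 1).

**Step 10 (key step).**
Risk: the tertiary propargylic C–O bond, which carries two donor-substituted aryl groups, may ionise at the metal or on trace acid. This would lead to a 1,3-acyloxy shift or elimination instead of cyclisation. The oxidative cyclisation may also be slow, because the ester prefers the extended rotamer that holds the two alkynes apart, and acetylene oligomerisation would then consume the catalyst.
Fallback: invert the ester so that the tether is a primary propargylic alkynoate, and add the two aryl groups afterwards. It sets out from 5 and 11. Alkyne 5 is lithiated and carboxylated to 3-[4-(methoxymethoxy)phenyl]prop-2-ynoic acid F1. Silyl ether 11 is lithiated and treated with paraformaldehyde to give 4-(tert-butyldimethylsilyloxy)but-2-yn-1-ol F2. Esterification of F1 with F2 by N,N'-dicyclohexylcarbodiimide and 4-(dimethylamino)pyridine gives 4-(tert-butyldimethylsilyloxy)but-2-yn-1-yl 3-[4-(methoxymethoxy)phenyl]prop-2-ynoate F3. Cycloaddition of F3 with acetylene 17 under RhCl(PPh3)3 should give 4-[(tert-butyldimethylsilyloxy)methyl]-7-[4-(methoxymethoxy)phenyl]isobenzofuran-1(3H)-one F4. Iodine–lithium exchange on 2 with n-BuLi gives [4-(methoxymethoxy)phenyl]lithium F5. An excess of F5 adds twice to the lactone carbonyl of F4 to give {3-[(tert-butyldimethylsilyloxy)methyl]-2-(hydroxymethyl)-6-[4-(methoxymethoxy)phenyl]phenyl}bis[4-(methoxymethoxy)phenyl]methanol F6. Oxidation of the primary benzylic alcohol of F6 with MnO2 gives hydroxy aldehyde 20, which closes to lactol 19. The route is rejoined at 19; any further oxidation would give 18, which is also on the route.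

**Step 9.**
Risk: acylation of the hindered alkoxide may be slow, so that conjugate addition to the ynoyl chloride competes. The product may also ionise during isolation.
Fallback: form the alkyne–carbonyl bond instead of the oxygen–acyl bond. It sets out from 9. Alkoxide 15 is treated with 1,1'-carbonyldiimidazole to give 1,1,3-tris[4-(methoxymethoxy)phenyl]prop-2-yn-1-yl 1H-imidazole-1-carboxylate F7. Lithium acetylide 12, made from 11, then displaces imidazolide at −78 °C to give ester 16, where the route is rejoined.

**Step 12.**
Risk: the lactol may stay closed. It is flanked on both sides and carries geminal aryl groups, so the open aldehyde 20 may be too scarce and too hindered for the phosphonate anion. Long exposure to base could also let the tertiary alkoxide add to the new alkyne.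
Fallback: Wittig chloromethylenation and elimination. It sets out from 19. The ylide from (chloromethyl)triphenylphosphonium chloride and NaN(SiMe3)2 converts the lactol to {3-[(tert-butyldimethylsilyloxy)methyl]-2-(2-chloroethenyl)-6-[4-(methoxymethoxy)phenyl]phenyl}bis[4-(methoxymethoxy)phenyl]methanol F8, expected as a mixture of E and Z isomers. Excess lithium diisopropylamide at −78 → 0 °C eliminates chloride to give alkyne 21, where the route is rejoined.

**Step 14.**
Risk: the four aryl acetals may cleave more slowly than the product tolerates. Longer exposure to acid invites Friedel–Crafts closure of the cation onto the C2 aryl ring to give a fluorene, hydroxymethylation of the free phenols by released formaldehyde, or addition of the benzylic hydroxyl to the alkyne.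
Fallback: a staged, aprotic unmasking. It sets out from 22. Trimethylsilyl triflate with 2,2'-bipyridyl in CH2Cl2 at 0 °C converts the aryl acetals to aryl silyl ethers by silyl transfer. Aqueous work-up then frees the phenols and dehydrates the carbinol to 4-{[3-{[(tert-butyldimethylsilyl)oxy]methyl}-6-(4-hydroxyphenyl)-2-[(4-hydroxyphenyl)ethynyl]phenyl](4-hydroxyphenyl)methylidene}cyclohexa-2,5-dien-1-one F9. AcOH/THF/H2O at room temperature removes the primary silyl ether of F9 and gives selaginellin 24.

## Further compounds

F1 | step 10 | 3-[4-(methoxymethoxy)phenyl]prop-2-ynoic acid | COCOc1ccc(cc1)C#CC(=O)O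
F2 | step 10 | 4-(tert-butyldimethylsilyloxy)but-2-yn-1-ol | OCC#CCO[Si](C)(C)C(C)(C)C
F3 | step 10 | 4-(tert-butyldimethylsilyloxy)but-2-yn-1-yl 3-[4-(methoxymethoxy)phenyl]prop-2-ynoate | COCOc1ccc(cc1)C#CC(=O)OCC#CCO[Si](C)(C)C(C)(C)C
F4 | step 10 | 4-[(tert-butyldimethylsilyloxy)methyl]-7-[4-(methoxymethoxy)phenyl]isobenzofuran-1(3H)-one | O=C1OCc2c(CO[Si](C)(C)C(C)(C)C)ccc(-c3ccc(OCOC)cc3)c12
F5 | step 10 | [4-(methoxymethoxy)phenyl]lithium | [Li]c1ccc(OCOC)cc1
F6 | step 10 | {3-[(tert-butyldimethylsilyloxy)methyl]-2-(hydroxymethyl)-6-[4-(methoxymethoxy)phenyl]phenyl}bis[4-(methoxymethoxy)phenyl]methanol | OCc1c(CO[Si](C)(C)C(C)(C)C)ccc(-c2ccc(OCOC)cc2)c1C(O)(c1ccc(OCOC)cc1)c1ccc(OCOC)cc1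
F7 | step 9 | 1,1,3-tris[4-(methoxymethoxy)phenyl]prop-2-yn-1-yl 1H-imidazole-1-carboxylate | COCOc1ccc(cc1)C#CC(OC(=O)n1ccnc1)(c1ccc(OCOC)cc1)c1ccc(OCOC)cc1
F8 | step 12 | {3-[(tert-butyldimethylsilyloxy)methyl]-2-(2-chloroethenyl)-6-[4-(methoxymethoxy)phenyl]phenyl}bis[4-(methoxymethoxy)phenyl]methanol (mixture of E and Z isomers) | ClC=Cc1c(CO[Si](C)(C)C(C)(C)C)ccc(-c2ccc(OCOC)cc2)c1C(O)(c1ccc(OCOC)cc1)c1ccc(OCOC)cc1
F9 | step 14 | 4-{[3-{[(tert-butyldimethylsilyl)oxy]methyl}-6-(4-hydroxyphenyl)-2-[(4-hydroxyphenyl)ethynyl]phenyl](4-hydroxyphenyl)methylidene}cyclohexa-2,5-dien-1-one | O=C1C=CC(=C(c2ccc(O)cc2)c2c(-c3ccc(O)cc3)ccc(CO[Si](C)(C)C(C)(C)C)c2C#Cc2ccc(O)cc2)C=C1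
A1 | alternative 1 | methyl 3-[bis(4-methoxyphenyl)methyl]-4-(4-methoxyphenyl)-2-[(4-methoxyphenyl)ethynyl]benzoate | COC(=O)c1ccc(-c2ccc(OC)cc2)c(C(c2ccc(OC)cc2)c2ccc(OC)cc2)c1C#Cc1ccc(OC)cc1
A2 | alternative 1 | methyl 6-[(4-methoxyphenyl)ethynyl]-2-oxo-2H-pyran-5-carboxylate | COC(=O)C1=C(C#Cc2ccc(OC)cc2)OC(=O)C=C1
A3 | alternative 1 | 1,1',1''-(prop-1-yne-1,3,3-triyl)tris(4-methoxybenzene) | COc1ccc(cc1)C#CC(c1ccc(OC)cc1)c1ccc(OC)cc1
A4 | alternative 2 | methyl 2-hydroxy-6-(4-methoxyphenyl)-3-{[(triisopropylsilyl)oxy]methyl}benzoate | COC(=O)c1c(O)c(CO[Si](C(C)C)(C(C)C)C(C)C)ccc1-c1ccc(OC)cc1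
A5 | alternative 2 | 1-methoxy-1,3-bis(trimethylsilyloxy)-5-(triisopropylsilyloxy)penta-1,3-diene (double-bond geometry not defined) | COC(O[Si](C)(C)C)=CC(O[Si](C)(C)C)=CCO[Si](C(C)C)(C(C)C)C(C)C
A6 | alternative 2 | 3,3-dimethoxy-1-(4-methoxyphenyl)propan-1-one | COc1ccc(cc1)C(=O)CC(OC)OC
A7 | alternative 3 | tert-butyl{[3-[methoxybis(4-methoxyphenyl)methyl]-4-(4-methoxyphenyl)-2-[(4-methoxyphenyl)ethynyl]phenyl]methoxy}dimethylsilane | COc1ccc(cc1)C#Cc1c(CO[Si](C)(C)C(C)(C)C)ccc(-c2ccc(OC)cc2)c1C(OC)(c1ccc(OC)cc1)c1ccc(OC)cc1
A8 | alternative 3 | {6-[(tert-butyldimethylsilyloxy)methyl]-2-[methoxybis(4-methoxyphenyl)methyl]-3-(4-methoxyphenyl)phenyl}(4-methoxyphenyl)methanone | COc1ccc(cc1)C(=O)c1c(CO[Si](C)(C)C(C)(C)C)ccc(-c2ccc(OC)cc2)c1C(OC)(c1ccc(OC)cc1)c1ccc(OC)cc1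
A9 | alternative 3 | lithium (trimethylsilyl)diazomethanide | [Li]C(=[N+]=[N-])[Si](C)(C)C
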